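**Retrosynthetic overview** (labdane numbering: ring A = C1–C5/C10, ring B = C5–C10, C9 carries OH and C11–C12, butenolide = C13–C16)

1. Target 24 ⇐ acetate 21 + 4-bromobutenolide 22 (C12–C13, B-alkyl Suzuki) ⇐ 9α-hydroxy-9β-vinyl decalin 19 ⇐ 9α,11-epoxide 18 ⇐ C9 ketone 16.
2. Key disconnection: C5–C10 and C6–C7 of 16 are cut together, back to the acyclic bromo dienone 14. Forward, ring A closes first (6-exo) and ring B second (6-endo) in one radical chain; no ring exists before this step.
3. Enabling feature: C9, the ring-B carbinol carbon between quaternary C10 and C8. As a ketone it makes C10 an α-keto radical site and C7=C8 a radical acceptor, so the unactivated vinyl group C5=C6 on the gem-dimethyl carbon C4 of ring A is inserted between them.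
4. The only stereocentre of the precursor is C3 (S, asymmetric reverse prenylation). It is relayed to C5 and C10 in the cascade; C8 follows by equilibration and C9 by α-face epoxidation.
5. Carbon sources: δ-valerolactone, MeI, prenylmagnesium chloride, isopropenylmagnesium bromide, two ylide CH2 units, 4-bromofuran-2(5H)-one.

Key step: step 8

Remark on the chemistry: the α-carbonyl methine that becomes C10 is carried as an epimer mixture from 3 to 14 and written without configuration, because it becomes a planar radical centre in step 8. Dienol ether 13 is expected as an E/Z mixture and is written without alkene geometry. In 23 the hindered tertiary hydroxyl is written free.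

**Step 1**
Reactants: 1 δ-valerolactone (tetrahydro-2H-pyran-2-one)
Product: 3 3-methyltetrahydro-2H-pyran-2-one (racemic), via lithium enolate 2 (not isolated)
Conditions: LiN(iPr)2, THF, −78 °C; MeI, DMPU, −78 → −40 °C
Reagents that add atoms: iodomethane, CI
Why: Enolate alkylation of the kinetic lactone enolate should install the methyl that becomes C20; the new centre is racemic and is erased in step 8.

**Step 2**
Reactants: 3 3-methyltetrahydro-2H-pyran-2-one
Product: 4 5-hydroxy-N-methoxy-N,2-dimethylpentanamide (racemic)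
Conditions: MeNH(OMe)·HCl, iPrMgCl, THF, −20 → 0 °C
Reagents that add atoms: N,O-dimethylhydroxylamine hydrochloride, CNOC.Cl
Why: Aminolysis of the lactone by the chloromagnesium amide (Weinreb amide formation from an ester) should open the ring and free the primary alcohol that becomes C3.

**Step 3**
Reactants: 4 5-hydroxy-N-methoxy-N,2-dimethylpentanamide
Product: 5 N-methoxy-N,2-dimethyl-5-oxopentanamide (racemic)
Conditions: TEMPO (cat.), PhI(OAc)2, CH2Cl2, rt
Reagents that add atoms: none
Why: Oxoammonium (TEMPO) oxidation should stop at the aldehyde and leave the Weinreb amide untouched.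

**Step 4**
Reactants: 5 N-methoxy-N,2-dimethyl-5-oxopentanamide; 6 prenylmagnesium chloride (3-methylbut-2-en-1-ylmagnesium chloride)
Product: 9 (5S)-5-hydroxy-N-methoxy-N,2,6,6-tetramethyloct-7-enamide (C2 epimers), via B-prenyldiisopinocampheylborane 7 (not isolated), via diisopinocampheylborinate 8 (not isolated)
Conditions: (+)-Ipc2BOMe [from (−)-α-pinene], 6, Et2O, −78 °C → rt; then 5, −78 °C; NaBO3·4H2O, THF/H2O, rt
Reagents that add atoms: none
Why: Asymmetric allylboration (Brown type) through a closed chair transition state with allyl transposition should deliver the 1,1-dimethylallyl unit (future C4–C6 with both methyls), and the (−)-α-pinene-derived isopinocampheyl groups should direct it to the Re face of the aldehyde, which sets the (S) carbinol that becomes C3.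

**Step 5**
Reactants: 9 (5S)-5-hydroxy-N-methoxy-N,2,6,6-tetramethyloct-7-enamide
Product: 10 (5S)-5-[(tert-butyldimethylsilyl)oxy]-N-methoxy-N,2,6,6-tetramethyloct-7-enamide (C2 epimers)
Conditions: TBSOTf, 2,6-lutidine, CH2Cl2, −78 → 0 °C
Reagents that add atoms: tert-butyldimethylsilyl trifluoromethanesulfonate, CC(C)(C)[Si](C)(C)OS(=O)(=O)C(F)(F)F
Why: Silyl triflate silylation should protect the hindered neopentyl alcohol as an ether that withstands the Grignard, radical, ylide and base steps ahead.

**Step 6**
Reactants: 10 (5S)-5-[(tert-butyldimethylsilyl)oxy]-N-methoxy-N,2,6,6-tetramethyloct-7-enamide; 11 isopropenylmagnesium bromide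
Product: 12 (7S)-7-[(tert-butyldimethylsilyl)oxy]-2,4,8,8-tetramethyldeca-1,9-dien-3-one (C4 epimers)
Conditions: 11 (2 equiv), THF, 0 °C; aq. NH4Cl
Reagents that add atoms: none
Why: Weinreb ketone synthesis: the chelated tetrahedral adduct should prevent over-addition and give the isopropenyl ketone (C7=C8 with its methyl, C9=O).

**Step 7**
Reactants: 12 (7S)-7-[(tert-butyldimethylsilyl)oxy]-2,4,8,8-tetramethyldeca-1,9-dien-3-one
Product: 14 (7S)-4-bromo-7-[(tert-butyldimethylsilyl)oxy]-2,4,8,8-tetramethyldeca-1,9-dien-3-one (C4 epimers), via trimethylsilyl dienol ether 13 (not isolated)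
Conditions: TMSOTf, Et3N, CH2Cl2, 0 °C; pentane/aq. NaHCO3, crude 13; NBS, THF, −78 → 0 °C
Reagents that add atoms: N-bromosuccinimide, BrN1C(=O)CCC1=O
Why: The ketone has a single enolisable position (the methine that becomes C10), so soft enolisation should give one regioisomeric silyl dienol ether, and NBS should brominate its electron-rich α-carbon much faster than either alkene (α-halogenation via a silyl enol ether).

**Step 8**
Reactants: 14 (7S)-4-bromo-7-[(tert-butyldimethylsilyl)oxy]-2,4,8,8-tetramethyldeca-1,9-dien-3-one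
Product: 16 (2R,4aS,6S,8aS)-6-[(tert-butyldimethylsilyl)oxy]-2,5,5,8a-tetramethyloctahydronaphthalen-1(2H)-one (trans-decalin; labdane numbering 3β-OTBS 5α-H 8α-Me 9-oxo 10β-Me), via 8β-methyl ketone 15 (not isolated)
Conditions: Bu3SnH (1.3 equiv) + AIBN (0.2 equiv) by syringe pump over 10 h, PhH (0.003 M), 80 °C; evaporate; NaOMe, MeOH, rt
Reagents that add atoms: none
Why: Bu3Sn• abstracts bromine from 14 to give the tertiary α-keto radical at C10, which closes ring A by 6-exo-trig attack on C5 of the vinyl group (C5–C10) and passes the spin to primary C6, which closes ring B by 6-endo-trig attack on the CH2 terminus C7 of the isopropenyl ketone (C6–C7); the tertiary α-keto radical at C8 then takes hydrogen from Bu3SnH and methoxide equilibrates C8. The closest known reaction type is the tin hydride-mediated tandem cyclization of an α-halo carbonyl radical onto an alkene and then an enone, the reductive counterpart of Mn(OAc)3 polycyclizations that give trans-decalins. C5 is set in a chair-like exo transition state of ring A in which the C3 silyl ether and the vinyl group are both equatorial, which places 5-H on the α face relative to the 3β-oxygen; C10 is set in the same transition state because the flat conjugated acyl group takes the outer (equatorial) site and the methyl the axial site beside the 4β-methyl, so C9 and C6 are trans and ring B can only close as a trans-decalin through a chair. C8 is under thermodynamic control: the equatorial 8α-methyl avoids the 1,3-diaxial clash with the C10 methyl that the 8β-epimer 15 suffers. The step needs 6-exo over 7-endo closure and cyclization before reduction in the first ring, which the quaternary C4 (no allylic hydrogen to lose, Thorpe–Ingold compression) and syringe-pump addition at high dilution are meant to secure, and 6-endo over 5-exo closure in the second ring, which the methyl on C8 and the matched polarity of alkyl radical and enone terminus secure.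

**Step 9**
Reactants: 16 the trans-decalone of step 8
Product: 17 3β-[(tert-butyldimethylsilyl)oxy]-9-methylidene analogue of 16 (exocyclic C9=C11; 5α-H 8α-Me 10β-Me)
Conditions: Ph3PCH3Br, KOtBu, toluene, 90 °C
Reagents that add atoms: methyltriphenylphosphonium bromide, C[P+](c1ccccc1)(c1ccccc1)c1ccccc1.[Br-]
Why: Wittig methylenation with the alkoxide-generated ylide at elevated temperature is the usual answer to ketones flanked by a quaternary carbon, and any base-induced epimerisation at C8 only returns the favoured 8α-methyl ketone before olefination.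

**Step 10**
Reactants: 17 the 9(11)-methylidene decalin
Product: 18 9α,11-epoxide of 17 (spiro-oxirane; oxygen α and axial; C11 β and equatorial)
Conditions: mCPBA, NaHCO3, CH2Cl2, 0 °C
Reagents that add atoms: 3-chloroperoxybenzoic acid, OOC(=O)c1cccc(Cl)c1
Why: Peracid (Prilezhaev) epoxidation should occur on the α face because the axial C10 methyl next to the exocyclic alkene blocks the β face, which fixes C9 with oxygen α and C11 β.

**Step 11**
Reactants: 18 the 9α,11-epoxide
Product: 19 3β-[(tert-butyldimethylsilyl)oxy]-9β-vinyl-trans-decalin-9α-ol (C11=C12 vinyl on C9; 8α-Me 10β-Me)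
Conditions: Me3SI, n-BuLi (4 equiv each), THF, −10 °C → rt
Reagents that add atoms: trimethylsulfonium iodide, C[S+](C)C.[I-]
Why: One-carbon homologation of an epoxide to an allylic alcohol with excess dimethylsulfonium methylide: the ylide should open the oxirane at its CH2 terminus (C11), the C9–O bond is untouched so C9 keeps its configuration, and a second ylide equivalent triggers loss of dimethyl sulfide to give the vinyl group.

**Step 12**
Reactants: 19 the silyl-protected vinyl carbinol
Product: 20 9β-vinyl-4,4,8α,10β-tetramethyl-trans-decalin-3β,9α-diol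
Conditions: Bu4NF, THF, 50 °C
Reagents that add atoms: none
Why: Fluoride-induced Si–O cleavage should free the C3 hydroxyl; no butenolide is present yet, so the basic fluoride is harmless.

**Step 13**
Reactants: 20 the 3β,9α-diol
Product: 21 3β-acetoxy-9β-vinyl-4,4,8α,10β-tetramethyl-trans-decalin-9α-ol
Conditions: Ac2O, pyridine, DMAP (cat.), CH2Cl2, rt
Reagents that add atoms: acetic anhydride, CC(=O)OC(C)=O
Why: DMAP-catalysed acylation should take only the secondary equatorial C3 hydroxyl, because the tertiary C9 hydroxyl sits between two fully substituted carbons.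

**Step 14**
Reactants: 21 the 3β-acetate; 22 4-bromofuran-2(5H)-one
Product: 24 (3S,5S,8R,9R,10S)-3-acetoxy-9-hydroxylabd-13-en-15,16-olide (3β-OAc 9α-OH 8α-Me; the target), via B-alkyl-9-BBN 23 (not isolated)
Conditions: 9-BBN dimer, THF, rt → 40 °C; then H2O, 22, PdCl2(dppf), AsPh3, Cs2CO3, DMF/THF/H2O, rt
Reagents that add atoms: none
Why: Anti-Markovnikov hydroboration should place boron on terminal C12, and B-alkyl Suzuki–Miyaura coupling with the β-bromobutenolide (a vinylogous acyl bromide that adds oxidatively with ease) should forge C12–C13 at room temperature without touching the acetate.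

**Compound list**

1 | δ-valerolactone (tetrahydro-2H-pyran-2-one) | O=C1CCCCO1 | starting material
2 | lithium enolate of 1 | [Li+].[O-]C1=CCCCO1 | intermediate (not isolated)
3 | 3-methyltetrahydro-2H-pyran-2-one (racemic) | CC1CCCOC1=O | intermediate
4 | 5-hydroxy-N-methoxy-N,2-dimethylpentanamide (racemic) | CC(CCCO)C(=O)N(C)OC | intermediate
5 | N-methoxy-N,2-dimethyl-5-oxopentanamide (racemic) | CC(CCC=O)C(=O)N(C)OC | intermediate
6 | prenylmagnesium chloride | CC(C)=CC[Mg]Cl | starting material
7 | B-prenyldiisopinocampheylborane, isopinocampheyl groups from (−)-α-pinene | CC(C)=CCB([C@H]1C[C@H]2C[C@@H]([C@@H]1C)C2(C)C)[C@H]1C[C@H]2C[C@@H]([C@@H]1C)C2(C)C | intermediate (not isolated)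
8 | diisopinocampheylborinate of 9 | C=CC(C)(C)[C@H](CCC(C)C(=O)N(C)OC)OB([C@H]1C[C@H]2C[C@@H]([C@@H]1C)C2(C)C)[C@H]1C[C@H]2C[C@@H]([C@@H]1C)C2(C)C | intermediate (not isolated)
9 | (5S)-5-hydroxy-N-methoxy-N,2,6,6-tetramethyloct-7-enamide (C2 epimers) | C=CC(C)(C)[C@@H](O)CCC(C)C(=O)N(C)OC | intermediate
10 | (5S)-5-[(tert-butyldimethylsilyl)oxy]-N-methoxy-N,2,6,6-tetramethyloct-7-enamide (C2 epimers) | C=CC(C)(C)[C@@H](O[Si](C)(C)C(C)(C)C)CCC(C)C(=O)N(C)OC | intermediate
11 | isopropenylmagnesium bromide | CC(=C)[Mg]Br | starting material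
12 | (7S)-7-[(tert-butyldimethylsilyl)oxy]-2,4,8,8-tetramethyldeca-1,9-dien-3-one (C4 epimers) | C=CC(C)(C)[C@@H](O[Si](C)(C)C(C)(C)C)CCC(C)C(=O)C(C)=C | intermediate
13 | trimethylsilyl dienol ether of 12 (E/Z mixture) | C=CC(C)(C)[C@@H](O[Si](C)(C)C(C)(C)C)CCC(C)=C(O[Si](C)(C)C)C(C)=C | intermediate (not isolated)
14 | (7S)-4-bromo-7-[(tert-butyldimethylsilyl)oxy]-2,4,8,8-tetramethyldeca-1,9-dien-3-one (C4 epimers) | C=CC(C)(C)[C@@H](O[Si](C)(C)C(C)(C)C)CCC(C)(Br)C(=O)C(C)=C | intermediate
15 | 8β-methyl epimer of 16 (axial C8 methyl) | CC(C)(C)[Si](C)(C)O[C@H]1CC[C@@]2(C)[C@@H](CC[C@H](C)C2=O)C1(C)C | intermediate (not isolated)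
16 | (2R,4aS,6S,8aS)-6-[(tert-butyldimethylsilyl)oxy]-2,5,5,8a-tetramethyloctahydronaphthalen-1(2H)-one (3β-OTBS, 5α-H, 8α-Me, 9-oxo, 10β-Me) | CC(C)(C)[Si](C)(C)O[C@H]1CC[C@@]2(C)[C@@H](CC[C@@H](C)C2=O)C1(C)C | intermediate
17 | 9-methylidene analogue of 16 (C9=C11) | CC(C)(C)[Si](C)(C)O[C@H]1CC[C@@]2(C)[C@@H](CC[C@@H](C)C2=C)C1(C)C | intermediate
18 | 9α,11-epoxide of 17 | CC(C)(C)[Si](C)(C)O[C@H]1CC[C@@]2(C)[C@@H](CC[C@@H](C)[C@]2(O3)C3)C1(C)C | intermediate
19 | 3β-[(tert-butyldimethylsilyl)oxy]-9β-vinyl-4,4,8α,10β-tetramethyl-trans-decalin-9α-ol | CC(C)(C)[Si](C)(C)O[C@H]1CC[C@@]2(C)[C@@H](CC[C@@H](C)[C@]2(O)C=C)C1(C)C | intermediate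
20 | 9β-vinyl-4,4,8α,10β-tetramethyl-trans-decalin-3β,9α-diol | O[C@H]1CC[C@@]2(C)[C@@H](CC[C@@H](C)[C@]2(O)C=C)C1(C)C | intermediate
21 | 3β-acetoxy-9β-vinyl-4,4,8α,10β-tetramethyl-trans-decalin-9α-ol | CC(=O)O[C@H]1CC[C@@]2(C)[C@@H](CC[C@@H](C)[C@]2(O)C=C)C1(C)C | intermediate
22 | 4-bromofuran-2(5H)-one | BrC1=CC(=O)OC1 | starting material
23 | B-alkyl-9-BBN from 21 (boron on C12) | CC(=O)O[C@H]1CC[C@@]2(C)[C@@H](CC[C@@H](C)[C@]2(O)CCB2C3CCCC2CCC3)C1(C)C | intermediate (not isolated)
24 | (3S,5S,8R,9R,10S)-3-acetoxy-9-hydroxylabd-13-en-15,16-olide | CC(=O)O[C@H]1CC[C@@]2(C)[C@@H](CC[C@@H](C)[C@]2(O)CCC2=CC(=O)OC2)C1(C)C | target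

**Step count and risks**

Total steps: 14. Longest linear sequence: 14 steps (1 → 24); 6, 11 and 22 are purchased.

Steps most likely to fail:

1. **Step 8 (key step).** The first ring closure may go 7-endo at the terminal vinyl carbon, the C10 radical may be reduced before it cyclizes, or the C3 silyl ether may discriminate the two chair transition states of ring A only weakly. Fallback in the polar manifold, setting out from 10 and coming back at 16: ozonolysis of the vinyl group of 10 (O3, CH2Cl2, −78 °C; Me2S) should give the neopentyl aldehyde F1. Horner–Wadsworth–Emmons olefination with diethyl (phenylsulfonyl)methylphosphonate (NaH, THF) should give the (E)-vinyl sulfone F2. Addition of 11 to the Weinreb amide should give the sulfonyl dienone F3. LiN(SiMe3)2 (THF, −78 → 0 °C) should then form the same two bonds by an intramolecular double Michael reaction (C10 enolate to C5, the α-sulfonyl carbanion at C6 to C7) to give the sulfonyl decalone F4. Buffered Na/Hg (Na2HPO4, MeOH, −20 °C) followed by NaOMe would remove the sulfone, equilibrate C8 and rejoin the route at 16.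

2. **Step 11.** The ylide may fail to reach the CH2 terminus of the hindered spiro-epoxide, or lithium iodide may induce rearrangement of the epoxide to the C9 aldehyde. Fallback setting out from 17 and coming back at 19: dihydroxylation from the same α face (OsO4 cat., N-methylmorpholine N-oxide, acetone/H2O) should give the 9α,11-diol F5. Selective oxidation of its primary hydroxyl (TEMPO, PhI(OAc)2) should give the α-hydroxy aldehyde F6, which cannot epimerise at fully substituted C9. Wittig methylenation (Ph3P=CH2 in excess, THF) would deliver 19.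

3. **Step 14.** Transmetalation of the hindered alkylborane may be slow enough that the base destroys the bromobutenolide or promotes conjugate addition of the C9 hydroxyl to the newly formed butenolide. Fallback setting out from 21 and coming back at 24: borane 23 is coupled instead with 3-bromofuran (PdCl2(dppf), K3PO4, DMF, 50 °C) to give the 3-alkylfuran F7, which carries no Michael acceptor. Base-directed singlet-oxygen oxidation (O2, rose bengal, hν, iPr2NEt, CH2Cl2, −78 °C) should give the γ-hydroxybutenolide F8, with the hydroxylated carbon next to the alkyl-bearing carbon. NaBH4 (EtOH, 0 °C) should reduce that masked aldehyde so that relactonisation gives 24.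

**Further compounds**

F1 | step 8 | (5S)-5-[(tert-butyldimethylsilyl)oxy]-N-methoxy-N,2,6,6-tetramethyl-7-oxoheptanamide (C2 epimers) | O=CC(C)(C)[C@@H](O[Si](C)(C)C(C)(C)C)CCC(C)C(=O)N(C)OC
F2 | step 8 | (5S,7E)-5-[(tert-butyldimethylsilyl)oxy]-N-methoxy-N,2,6,6-tetramethyl-8-(phenylsulfonyl)oct-7-enamide (C2 epimers) | O=S(=O)(/C=C/C(C)(C)[C@@H](O[Si](C)(C)C(C)(C)C)CCC(C)C(=O)N(C)OC)c1ccccc1
F3 | step 8 | (7S,9E)-7-[(tert-butyldimethylsilyl)oxy]-2,4,8,8-tetramethyl-10-(phenylsulfonyl)deca-1,9-dien-3-one (C4 epimers) | O=S(=O)(/C=C/C(C)(C)[C@@H](O[Si](C)(C)C(C)(C)C)CCC(C)C(=O)C(C)=C)c1ccccc1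
F4 | step 8 | 6-(phenylsulfonyl) derivative of 16 (mixture at C6 and C8) | CC(C)(C)[Si](C)(C)O[C@H]1CC[C@@]2(C)[C@@H](C(CC(C)C2=O)S(=O)(=O)c2ccccc2)C1(C)C
F5 | step 11 | 9α,11-diol from 17 (9α-hydroxy-9β-hydroxymethyl) | CC(C)(C)[Si](C)(C)O[C@H]1CC[C@@]2(C)[C@@H](CC[C@@H](C)[C@]2(O)CO)C1(C)C
F6 | step 11 | 9α-hydroxy-9β-carbaldehyde from F5 | CC(C)(C)[Si](C)(C)O[C@H]1CC[C@@]2(C)[C@@H](CC[C@@H](C)[C@]2(O)C=O)C1(C)C
F7 | step 14 | 3β-acetoxy-9α-hydroxy-15,16-epoxylabda-13(16),14-diene (3-alkylfuran) | CC(=O)O[C@H]1CC[C@@]2(C)[C@@H](CC[C@@H](C)[C@]2(O)CCc2ccoc2)C1(C)C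
F8 | step 14 | 16-hydroxy derivative of 24 (γ-hydroxybutenolide, C16 epimers) | CC(=O)O[C@H]1CC[C@@]2(C)[C@@H](CC[C@@H](C)[C@]2(O)CCC2=CC(=O)OC2O)C1(C)C
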